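**Strategy.** Everything rests on one cut: the C2–C1' bond between the pyranone ring and the unbranched C29 chain. C2 is the β-carbon of the C4 enone, and the chain is what remains of triacontanoic acid after loss of CO2. The nonacosyl radical freed from the redox-active ester of that acid is therefore added to C2 of a chromone-3-carboxylic acid. In one operation the chain is attached, the activating C3 carboxyl is expelled and a 2-alkylchroman-4-one results. The acceptor, 5,7-dimethoxy-6-methyl-4-oxo-4H-chromene-3-carboxylic acid, comes from a symmetric phenol, which fixes the methyl group between the two oxygens. Dehydrogenation and ether cleavage complete the target.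

Key step: step 6

Remark on the chemistry: the target has no stereocentre. Chromanone 12 is carried as the racemate and β-keto acid 11 as a diastereomer mixture, because C2 becomes sp2 again in step 7.

**Step 1**
Reactants: 1 2,6-dimethoxytoluene
Product: 3 3,5-dimethoxy-4-methylphenol, via aryl pinacol boronate 2 (not isolated)
Conditions: [Ir(OMe)(cod)]2 (cat.), dtbpy (cat.), B2pin2, THF, 80 °C; evaporate; then KHSO5 (as Oxone, 2KHSO5·KHSO4·K2SO4), acetone/H2O, rt
Reagents that add atoms: potassium peroxymonosulfate, [K+].[O-]S(=O)(=O)OO (phenolic oxygen of 3); bis(pinacolato)diboron, CC1(C)OB(OC1(C)C)B1OC(C)(C)C(C)(C)O1 (boryl group of 2 only)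
Why: Iridium-catalysed C–H borylation is sterically governed and should occur only at C4, the one ring position without an ortho substituent, after which peroxymonosulfate oxidation of the C–B bond (aryl shift from boron to oxygen) should give the phenol in the one-pot borylation/oxidation manner.

**Step 2**
Reactants: 3 3,5-dimethoxy-4-methylphenol
Product: 5 1-(6-hydroxy-2,4-dimethoxy-3-methylphenyl)ethan-1-one, via aryl acetate 4 (not isolated)
Conditions: Ac2O, BF3·OEt2, 85 °C; then aq. NaOAc
Reagents that add atoms: acetic anhydride, CC(=O)OC(C)=O
Why: O-Acetylation followed by BF3-promoted Fries rearrangement (Friedel–Crafts acylation) should place the acetyl group ortho to the hydroxyl, since the para position carries the methyl group and the two ortho positions are equivalent by symmetry, so only one regioisomer can form.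

**Step 3**
Reactants: 5 1-(6-hydroxy-2,4-dimethoxy-3-methylphenyl)ethan-1-one
Product: 6 5,7-dimethoxy-6-methyl-4-oxo-4H-chromene-3-carbaldehyde
Conditions: POCl3, DMF, 0 °C → 50 °C; then ice/H2O
Reagents that add atoms: N,N-dimethylformamide, CN(C)C=O (C2 and the formyl carbon); water, O (formyl oxygen)
Why: In this Vilsmeier–Haack reaction of an ortho-hydroxyacetophenone the chloroiminium reagent should formylate the acetyl methyl group twice, the phenolic oxygen should close the pyranone ring with loss of dimethylamine, and hydrolysis of the remaining iminium should give the 3-formylchromone, the benzene ring being deactivated toward formylation by the ketone.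

**Step 4**
Reactants: 6 5,7-dimethoxy-6-methyl-4-oxo-4H-chromene-3-carbaldehyde
Product: 7 5,7-dimethoxy-6-methyl-4-oxo-4H-chromene-3-carboxylic acid
Conditions: NaClO2, NaH2PO4, 2-methyl-2-butene, t-BuOH/THF/H2O, 0 °C → rt
Reagents that add atoms: sodium chlorite, [Na+].[O-]Cl=O
Why: Pinnick (Lindgren) oxidation by chlorous acid under buffered, weakly acidic conditions should convert the aldehyde into the acid without opening the base-sensitive pyranone ring, while 2-methyl-2-butene consumes the hypochlorous acid that could otherwise chlorinate C8.

**Step 5**
Reactants: 8 triacontanoic acid; 9 N-hydroxyphthalimide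
Product: 10 1,3-dioxoisoindolin-2-yl triacontanoate
Conditions: DIC, DMAP (cat.), CH2Cl2/THF, 40 °C
Reagents that add atoms: none
Why: Carbodiimide (Steglich-type) esterification through the O-acylisourea with DMAP as acyl-transfer catalyst is the standard route to N-acyloxyphthalimides and needs only gentle warming to keep the C30 acid dissolved.

**Step 6**
Reactants: 7 5,7-dimethoxy-6-methyl-4-oxo-4H-chromene-3-carboxylic acid; 10 1,3-dioxoisoindolin-2-yl triacontanoate
Product: 12 rac-5,7-dimethoxy-6-methyl-2-nonacosylchroman-4-one, via beta-keto acid 11 (not isolated)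
Conditions: Ru(bpy)3(PF6)2 (cat.), i-Pr2NEt, degassed CH2Cl2, blue LEDs (450 nm), N2, 30–35 °C
Reagents that add atoms: none
Why: The photoexcited divalent ruthenium complex is quenched reductively by i-Pr2NEt, and the reduced complex (formally monovalent ruthenium) passes one electron to ester 10, which fragments into phthalimide anion, CO2 and the primary nonacosyl radical. This nucleophilic radical should add to C2 of 7; the resulting C3 radical, stabilised by both the ketone and the carboxyl group, is reduced and protonated to β-keto acid 11, which loses CO2 in the flask to give 12. The closest known reaction type is the photoredox doubly decarboxylative Giese addition of N-acyloxyphthalimides to chromone-3-carboxylic acids, which gives 2-alkylchroman-4-ones. No ring is closed, and the new C2 stereocentre forms racemic because no chiral element is present, which is harmless since step 7 flattens C2. The selectivity needed is C2 over C3, the C4 carbonyl carbon and the benzene ring; it rests on polarity matching, C2 being the β-position of both the ketone and the carboxyl acceptor, with the C3 carboxyl outweighing the donor effect of the 5- and 7-methoxy groups and of O1.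

**Step 7**
Reactants: 12 rac-5,7-dimethoxy-6-methyl-2-nonacosylchroman-4-one
Product: 13 5,7-dimethoxy-6-methyl-2-nonacosyl-4H-chromen-4-one
Conditions: DDQ, 1,4-dioxane, reflux
Reagents that add atoms: none
Why: In this DDQ dehydrogenation of a chroman-4-one, hydride abstraction from C2 of the enol tautomer, assisted by the lone pair of O1, should give a 4-hydroxybenzopyrylium ion that loses a proton to form the aromatic pyranone and thereby removes the C2 stereocentre.

**Step 8**
Reactants: 13 5,7-dimethoxy-6-methyl-2-nonacosyl-4H-chromen-4-one
Product: 14 5,7-dihydroxy-6-methyl-2-nonacosyl-4H-chromen-4-one (target)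
Conditions: BBr3 (excess), CH2Cl2, −78 °C → rt; then H2O
Reagents that add atoms: none
Why: Lewis-acid ether cleavage with BBr3 (coordination at the ether oxygen, then SN2 attack of bromide on the methyl carbon) should remove both methyl groups, the 5-methoxy group first through chelation with the C4 carbonyl, while the pyranone ring and the saturated chain are inert.

**Compound list**

1 | 2,6-dimethoxytoluene | COc1cccc(OC)c1C | starting material
2 | 2-(3,5-dimethoxy-4-methylphenyl)-4,4,5,5-tetramethyl-1,3,2-dioxaborolane | COc1cc(B2OC(C)(C)C(C)(C)O2)cc(OC)c1C | intermediate (not isolated)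
3 | 3,5-dimethoxy-4-methylphenol | COc1cc(O)cc(OC)c1C | intermediate
4 | 3,5-dimethoxy-4-methylphenyl acetate | COc1cc(OC(C)=O)cc(OC)c1C | intermediate (not isolated)
5 | 1-(6-hydroxy-2,4-dimethoxy-3-methylphenyl)ethan-1-one | CC(=O)c1c(O)cc(OC)c(C)c1OC | intermediate
6 | 5,7-dimethoxy-6-methyl-4-oxo-4H-chromene-3-carbaldehyde | COc1cc2occ(C=O)c(=O)c2c(OC)c1C | intermediate
7 | 5,7-dimethoxy-6-methyl-4-oxo-4H-chromene-3-carboxylic acid | COc1cc2occ(C(=O)O)c(=O)c2c(OC)c1C | intermediate
8 | triacontanoic acid | CCCCCCCCCCCCCCCCCCCCCCCCCCCCCC(=O)O | starting material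
9 | N-hydroxyphthalimide | O=C1c2ccccc2C(=O)N1O | starting material
10 | 1,3-dioxoisoindolin-2-yl triacontanoate | CCCCCCCCCCCCCCCCCCCCCCCCCCCCCC(=O)ON1C(=O)c2ccccc2C1=O | intermediate
11 | 5,7-dimethoxy-6-methyl-2-nonacosyl-4-oxochromane-3-carboxylic acid (racemic, diastereomer mixture) | CCCCCCCCCCCCCCCCCCCCCCCCCCCCCC1Oc2cc(OC)c(C)c(OC)c2C(=O)C1C(=O)O | intermediate (not isolated)
12 | rac-5,7-dimethoxy-6-methyl-2-nonacosylchroman-4-one | CCCCCCCCCCCCCCCCCCCCCCCCCCCCCC1CC(=O)c2c(OC)c(C)c(OC)cc2O1 | intermediate
13 | 5,7-dimethoxy-6-methyl-2-nonacosyl-4H-chromen-4-one | CCCCCCCCCCCCCCCCCCCCCCCCCCCCCc1cc(=O)c2c(OC)c(C)c(OC)cc2o1 | intermediate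
14 | 5,7-dihydroxy-6-methyl-2-nonacosyl-4H-chromen-4-one | CCCCCCCCCCCCCCCCCCCCCCCCCCCCCc1cc(=O)c2c(O)c(C)c(O)cc2o1 | target

**Step count.** Total: 8 steps. Longest linear sequence: 7 steps (steps 1, 2, 3, 4, 6, 7, 8 from 2,6-dimethoxytoluene); step 5 is a one-step side branch.

**Steps most likely to fail**

1. Step 6. The primary radical may be reduced (hydrogen-atom transfer from the amine radical cation) before the electron-rich, carboxylate-form acceptor captures it, and the C30 ester may not stay in solution. The fallback gives up the radical addition and builds the pyranone ring around the chain by Claisen condensation and cyclodehydration. It sets out from acetophenone 5 and acid 8 and returns at chromone 13, bypassing steps 3 to 7. Acid 8 is esterified (MeOH, cat. H2SO4, toluene, reflux) to methyl triacontanoate F1. The sodium dianion of 5 (NaH, THF, reflux) is acylated at the acetyl carbon by F1 to give 1-(6-hydroxy-2,4-dimethoxy-3-methylphenyl)dotriacontane-1,3-dione F2. TsOH in toluene at reflux should then close the ring by attack of the phenol on the distal carbonyl and loss of water, giving 13.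

2. Step 7. Hydride abstraction at the non-benzylic C2 may be sluggish, leaving conversion incomplete, and oxidation at the benzylic 6-methyl group may compete. The fallback is a Saegusa–Ito sequence from 12 back to 13. Soft enolisation (Me3SiOTf, Et3N, CH2Cl2, 0 °C) should give trimethyl[(5,7-dimethoxy-6-methyl-2-nonacosyl-2H-chromen-4-yl)oxy]silane F3. Pd(OAc)2 in MeCN/THF then forms the C3 palladium enolate, and β-hydride elimination of the C2 hydrogen should deliver 13.

3. Step 8. Cleavage of the non-chelated 7-methyl ether may stop short, with partly demethylated boron complexes of the waxy product precipitating. The fallback sets out from 13 and returns at 14 in two stages of different mechanism. BCl3 (CH2Cl2, −20 → 0 °C) removes only the chelated 5-methyl group, giving 5-hydroxy-7-methoxy-6-methyl-2-nonacosyl-4H-chromen-4-one F4. NaSEt in DMF at 120 °C then cleaves the 7-methyl ether by SN2 attack of thiolate on the methyl carbon, the leaving phenoxide being para to the C4 carbonyl; acidic work-up should give 14.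

**Further compounds**

F1 | step 6 | methyl triacontanoate | CCCCCCCCCCCCCCCCCCCCCCCCCCCCCC(=O)OC
F2 | step 6 | 1-(6-hydroxy-2,4-dimethoxy-3-methylphenyl)dotriacontane-1,3-dione | CCCCCCCCCCCCCCCCCCCCCCCCCCCCCC(=O)CC(=O)c1c(O)cc(OC)c(C)c1OC
F3 | step 7 | trimethyl[(5,7-dimethoxy-6-methyl-2-nonacosyl-2H-chromen-4-yl)oxy]silane (racemic) | CCCCCCCCCCCCCCCCCCCCCCCCCCCCCC1C=C(O[Si](C)(C)C)c2c(OC)c(C)c(OC)cc2O1
F4 | step 8 | 5-hydroxy-7-methoxy-6-methyl-2-nonacosyl-4H-chromen-4-one | CCCCCCCCCCCCCCCCCCCCCCCCCCCCCc1cc(=O)c2c(O)c(C)c(OC)cc2o1
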